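Amounts first: the solid substrate runs from 6.4 mM on Friday to 50 mM in south, against 50.0 mM of reagent.

| flask | solid substrate | reagent | catalyst | remark | time |
|---|---|---|---|---|---|
| Friday's | 6.4 mM | 50 mM | 2 mM | run made earlier |  |
| Thursday's | 34 mM | 50 mM | 2 mM | run made earlier |  |
| north-east | 8.0 mM | 50.0 mM | 2.0 mM |  | 2.0 min |
| south-east | 12 mM | 50.0 mM | 2.0 mM |  | 2.0 min |
| east | 20 mM | 50.0 mM | 2.0 mM |  | 2.0 min |
| north | 30 mM | 50.0 mM | 2.0 mM |  | 2.0 min |
| south | 50 mM | 50.0 mM | 2.0 mM |  | 2.0 min |

- Friday's (time / s: target / %): 10.0: 80.7; 15.0: 91.4; 30.0: 92.8; 40.0: 92.8; 60.0: 91.8
- Thursday's (time / s: target / %): 10.0: 16.0; 15.0: 25.2; 30.0: 43.0; 60.0: 74.3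

(scatter of a reading: 1 percentage point)

- solid, in amounts per volume of the solution: solid substrate
- at the start none of the solid substrate is in solution
- "hardly changes" means that all values lie within two and a half points (for a concentration: within two and a half percent of the largest)

1. amount of target at the end, in percent of the solid substrate charged for north-east, south-east, east, north, south, in this order
2. how that number moves from the first to the last of them (falls all the way / rises all the way / falls, then rises / hardly changes / rises, then falls)

Over the first 10.0 s, Friday's flask makes 0.516 mM s⁻¹ of target and Thursday's 0.544 mM s⁻¹, about the same, although Thursday's holds 5.31 times the solid. So the solid charge does not show in the early rate. But Thursday's rate sinks to 0.355 mM s⁻¹ between 30.0 s and 60.0 s, and I read that as c(reagent) falling, one reagent going per target.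

So I carry a pseudo-first-order constant as a time: the reagent time, 85.3 s, in which c(reagent) falls by a factor e while solid feeds the solution. It comes from Thursday's last reading.

Friday's target readings flatten at 92.8%, with reagent in excess, so I read a small loss beside the target and trim the row by it. By my reagent time, north reaches its charge at 78.1 s, inside 2.0 min. By the same time south, charged level with its reagent, gets 37.8 mM, or 75.5%.

The forecast says 92.5%, 92.3%, 92%, 91%, 74%, falls all the way, and for south its ground is that “reagent-limited conversion gives about 37 mM maximum”; for south my figure stands a little higher.

    solid substrate ⇌ starting material, rate k1*(cs1 - [starting material]) while solid is left; crystals form when [starting material] > cs1 (solubility = 3.20 mM, k = 2.80 s⁻¹)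
    2 starting material → self-condensation product (k = 4.10 M⁻¹ s⁻¹)
    starting material + reagent + catalyst → target + catalyst, rate k3*[starting material]*[reagent]*[catalyst]/(1 + ([starting material]/sat3)) (0.900 mM, k = 8700 M⁻² s⁻¹)

The flasks give 91.5%, 90.2%, 88.5%, 86.5%, 76.5%: falls all the way. South still holds 5.20% of its charge as starting material, the dissolved form of the solid substrate, at 2.00 min. At 1.00 min, with 33.5% of south's charge still solid, the reagent time leaves south 49.5% of its reagent, and the flask has 48.6%.

The runs are simulated with constants of no real substance; scatter was added.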